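**Retrosynthetic overview**
- The strategy rests on C2 of the dihydropyranone ring C, the only stereocentre: it is benzylic, bound to O1 and carries catechol ring B. Cutting C2–C1' leads back to the flat, achiral 5-hydroxy-7-methoxy-8-prenylchromone 8 and the MOM-protected arylboronic acid 13 (asymmetric 1,4-arylation, then MOM removal).
- The C8 prenyl group lies between O1 and the C7 methoxy group and is para to O5, so it is delivered from the 5-O-prenyl ether 5 by a para-Claisen–Cope shift (O5 to C6, then C6 to C8).
- Ring C of 5 is closed through the O1–C2 bond from the enaminone of acetophenone 3, itself the mono-prenyl ether of the symmetric 2',6'-dihydroxy-4'-methoxyacetophenone 1.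
- Boronic acid 13 comes from 4-bromocatechol 9 by bis-MOM protection and bromine–lithium exchange/borylation.
- Ring order: ring A is bought, ring C is closed in step 2, the prenyl group migrates in step 3, and ring B is attached last in step 6.

Key step: step 6

Assumption: compound 1 is taken as a catalogue chemical, and the (R)-antipode of the t-BuPyOx ligand is taken to give the 2S product by analogy with its sense of induction on cyclic enones; a small-scale run with chiral HPLC and CD assignment would confirm this, and the other antipode would be used if the sense is reversed.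

**Step 1**
Reactants: 1 2',6'-dihydroxy-4'-methoxyacetophenone; 2 prenyl bromide
Product: 3 2'-hydroxy-4'-methoxy-6'-(3-methylbut-2-enyloxy)acetophenone
Conditions: K2CO3 (1.1 equiv), 2 (1.05 equiv), acetone, reflux
Reagents that add atoms: none
Why: Williamson O-alkylation of one of the two equivalent phenols; the remaining hydroxyl stays hydrogen-bonded to the ketone and is far less nucleophilic, so mono-etherification should dominate.

**Step 2**
Reactants: 3 2'-hydroxy-4'-methoxy-6'-(3-methylbut-2-enyloxy)acetophenone
Product: 5 7-methoxy-5-(prenyloxy)chromen-4-one, via enaminone 4 (not isolated)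
Conditions: Me2NCH(OMe)2 (2 equiv), toluene, 95 °C; evaporate; then 1 M aq. H2SO4/CH2Cl2, rt
Reagents that add atoms: N,N-dimethylformamide dimethyl acetal, COC(OC)N(C)C
Why: Enaminone condensation at the methyl ketone followed by acid-triggered addition–elimination of the free phenol onto the β-carbon (O1–C2 bond formation, loss of dimethylamine) is the standard enaminone route to 2,3-unsubstituted chromones, and dilute acid at room temperature should spare the allylic aryl ether.

**Step 3**
Reactants: 5 7-methoxy-5-(prenyloxy)chromen-4-one
Product: 8 5-hydroxy-7-methoxy-8-prenylchromen-4-one, via ortho-dienone 6 (not isolated), via para-dienone 7 (not isolated)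
Conditions: Eu(fod)3 (10 mol%), CHCl3, 60 °C, sealed tube
Reagents that add atoms: none
Why: Trivalent europium (as europium tris(6,6,7,7,8,8,8-heptafluoro-2,2-dimethyl-3,5-octanedionate)) chelates C4=O and O5 and accelerates the aromatic Claisen shift to C6; the non-aromatic dienone 6 then undergoes a Cope shift to C8 and dienone 7 enolises, so this para-Claisen–Cope cascade places the unrearranged prenyl group para to O5 and frees the chelated 5-OH.

**Step 4**
Reactants: 9 4-bromocatechol
Product: 10 4-bromo-1,2-bis(methoxymethoxy)benzene
Conditions: NaH (2.4 equiv), MOMCl (2.4 equiv), DMF, 0 °C to rt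
Reagents that add atoms: chloromethyl methyl ether, COCCl
Why: Double Williamson etherification of the catechol dianion masks both phenols as base-stable acetals, with the aryl bromide untouched.

**Step 5**
Reactants: 10 4-bromo-1,2-bis(methoxymethoxy)benzene
Product: 13 3,4-bis(methoxymethoxy)phenylboronic acid, via aryllithium 11 (not isolated), via lithium aryltriisopropoxyborate 12 (not isolated)
Conditions: n-BuLi (1.1 equiv), THF, −78 °C; B(Oi-Pr)3 (1.5 equiv), −78 °C to rt; then 1 M HCl to pH 5–6, 0 °C
Reagents that add atoms: triisopropyl borate, CC(C)OB(OC(C)C)OC(C)C; water, O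
Why: Bromine–lithium exchange at −78 °C outruns MOM-directed ortho-lithiation, and trapping the aryllithium with the borate followed by mildly acidic hydrolysis should give the boronic acid with both acetals intact.

**Step 6**
Reactants: 8 5-hydroxy-7-methoxy-8-prenylchromen-4-one; 13 3,4-bis(methoxymethoxy)phenylboronic acid
Product: 14 (2S)-5-hydroxy-7-methoxy-2-[3,4-bis(methoxymethoxy)phenyl]-8-prenylchroman-4-one
Conditions: Pd(OCOCF3)2 (5–10 mol%), (R)-t-BuPyOx [(R)-4-tert-butyl-2-(pyridin-2-yl)-4,5-dihydrooxazole] (6–12 mol%), NH4PF6 (30 mol%), H2O (5 equiv), 13 (2 equiv), ClCH2CH2Cl, 40–60 °C, Ar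
Reagents that add atoms: none
Why: The aryl group of 13 transmetalates to the cationic divalent palladium–ligand complex, the C2=C3 bond of 8 inserts into the Pd–aryl bond with the aryl going to C2 in the enantiodetermining step, and water protonates the resulting Pd enolate, releasing the flavanone and returning divalent palladium without a redox cycle. The closest known reaction type is the palladium/pyridine-oxazoline-catalysed asymmetric conjugate addition of arylboronic acids to chromones and other cyclic enones. No ring is closed, since rings A, B and C are already in place; only the C2–C1' bond forms. The new C2 stereocentre is controlled by the ligand alone, whose tert-butyl group shields one enantioface of the planar, achiral chromone, the (R)-ligand being expected to give 2S. The step needs enantioface selectivity and 1,4-addition rather than β-hydride elimination to the flavone; the rigid s-trans enone, the hydrogen bond from 5-OH to C4=O (which raises the electrophilicity of C2 under neutral aqueous conditions) and fast protonolysis by the added water and ammonium salt should secure these. The trisubstituted prenyl alkene is too hindered to bind or insert, and the MOM ethers keep the catechol from chelating palladium.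

**Step 7**
Reactants: 14 (2S)-5-hydroxy-7-methoxy-2-[3,4-bis(methoxymethoxy)phenyl]-8-prenylchroman-4-one
Product: 15 (2S)-2-(3,4-dihydroxyphenyl)-5-hydroxy-7-methoxy-8-(3-methylbut-2-enyl)chroman-4-one (CNP0294928.1)
Conditions: HCl (1.25 M in MeOH), MeOH, rt to 40 °C
Reagents that add atoms: none
Why: Acid-catalysed acetal exchange in methanol removes both aryl MOM ethers as dimethoxymethane; the prenyl group has no free ortho hydroxyl to cyclise onto, and the absence of base keeps the retro-oxa-Michael racemisation path of the 5-hydroxyflavanone closed.

**Compound list**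
1 | 2',6'-dihydroxy-4'-methoxyacetophenone | CC(=O)c1c(O)cc(OC)cc1O | starting material
2 | prenyl bromide (1-bromo-3-methylbut-2-ene) | CC(C)=CCBr | starting material
3 | 2'-hydroxy-4'-methoxy-6'-(3-methylbut-2-enyloxy)acetophenone | CC(=O)c1c(O)cc(OC)cc1OCC=C(C)C | intermediate
4 | (E)-3-(dimethylamino)-1-[2-hydroxy-4-methoxy-6-(prenyloxy)phenyl]prop-2-en-1-one | CN(C)/C=C/C(=O)c1c(O)cc(OC)cc1OCC=C(C)C | intermediate (not isolated)
5 | 7-methoxy-5-(prenyloxy)chromen-4-one | COc1cc(OCC=C(C)C)c2c(=O)ccoc2c1 | intermediate
6 | 7-methoxy-6-(2-methylbut-3-en-2-yl)-6H-chromene-4,5-dione (ortho-dienone, racemic at C6) | COC1=CC2=C(C(=O)C=CO2)C(=O)C1C(C)(C)C=C | intermediate (not isolated)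
7 | 7-methoxy-8-(3-methylbut-2-enyl)-8H-chromene-4,5-dione (para-dienone, racemic at C8) | COC1=CC(=O)C2=C(OC=CC2=O)C1CC=C(C)C | intermediate (not isolated)
8 | 5-hydroxy-7-methoxy-8-prenylchromen-4-one | COc1cc(O)c2c(=O)ccoc2c1CC=C(C)C | intermediate
9 | 4-bromocatechol | Oc1ccc(Br)cc1O | starting material
10 | 4-bromo-1,2-bis(methoxymethoxy)benzene | COCOc1ccc(Br)cc1OCOC | intermediate
11 | 3,4-bis(methoxymethoxy)phenyllithium | [Li]c1ccc(OCOC)c(OCOC)c1 | intermediate (not isolated)
12 | lithium [3,4-bis(methoxymethoxy)phenyl]triisopropoxyborate | [Li+].CC(C)O[B-](OC(C)C)(OC(C)C)c1ccc(OCOC)c(OCOC)c1 | intermediate (not isolated)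
13 | 3,4-bis(methoxymethoxy)phenylboronic acid | COCOc1ccc(B(O)O)cc1OCOC | intermediate
14 | (2S)-5-hydroxy-7-methoxy-2-[3,4-bis(methoxymethoxy)phenyl]-8-prenylchroman-4-one | COc1cc(O)c2c(c1CC=C(C)C)O[C@H](c1ccc(OCOC)c(OCOC)c1)CC2=O | intermediate
15 | (2S)-2-(3,4-dihydroxyphenyl)-5-hydroxy-7-methoxy-8-(3-methylbut-2-enyl)chroman-4-one | COc1cc(O)c2c(c1CC=C(C)C)O[C@H](c1ccc(O)c(O)c1)CC2=O | target

**Step count**
Total step count: 7. Longest linear sequence: 5 steps (steps 1, 2, 3, 6, 7); the boronic acid branch is steps 4 and 5.

**Steps most likely to fail**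

Step 6. The chelating 5-hydroxy-4-ketone unit may sequester palladium, insertion into the electron-rich chromone may be slow against protodeboronation of the electron-rich boronic acid, β-hydride elimination may divert material to the flavone, or enantioface selectivity may be poor. The fallback sets out from 8 and changes both the metal and the state of O5. Acetylation (Ac2O, pyridine, cat. DMAP, CH2Cl2) would give 5-acetoxy-7-methoxy-8-prenylchromen-4-one F1, which no longer chelates and is a better acceptor. A base-free asymmetric 1,4-addition of 13 catalysed by monovalent rhodium ([RhOH(cod)]2, cod = 1,5-cyclooctadiene, with an electron-poor atropisomeric bisphosphine of the MeO-BIPHEP family of the appropriate hand, toluene/H2O, rt) would give (2S)-5-acetoxy-7-methoxy-2-[3,4-bis(methoxymethoxy)phenyl]-8-prenylchroman-4-one F2. HCl in methanol as in step 7 should then remove both MOM ethers and methanolyse the aryl acetate in one operation, so the fallback comes back to the route at 15.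

Step 3. The cascade may stop after the first shift by rearomatisation to the 6-(1,1-dimethylallyl) isomer, or the allylic ether may ionise with loss of the prenyl group. The fallback sets out from 1 and builds the C8 side chain by an ortho-Claisen shift from the oxygen that becomes O1, followed by olefin cross-metathesis.
- Mono-O-allylation of 1 (allyl bromide, K2CO3, acetone) would give 2'-allyloxy-6'-hydroxy-4'-methoxyacetophenone F3.
- Masking the remaining phenol (NaH, MOMCl, DMF) would give 2'-allyloxy-4'-methoxy-6'-(methoxymethoxy)acetophenone F4.
- Thermal Claisen rearrangement (N,N-diethylaniline, 190 °C) can only reach the single free ortho position and should give 3'-allyl-2'-hydroxy-4'-methoxy-6'-(methoxymethoxy)acetophenone F5.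
- Condensation with N,N-dimethylformamide dimethyl acetal would give the enaminone (E)-1-[3-allyl-2-hydroxy-4-methoxy-6-(methoxymethoxy)phenyl]-3-(dimethylamino)prop-2-en-1-one F6, not isolated. HCl in methanol at 40 °C should close the pyranone through the only free phenol to 8-allyl-7-methoxy-5-(methoxymethoxy)chromen-4-one F7, not isolated, and then cleave the peri MOM ether to 8-allyl-5-hydroxy-7-methoxychromen-4-one F8.
- Cross-metathesis of F8 with 2-methylbut-2-ene (second-generation Grubbs catalyst, RuCl2(=CHPh)(H2IMes)(PCy3), CH2Cl2, 40 °C) would convert the allyl into the prenyl group, and the fallback comes back to the route at 8.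

Step 2. The peri prenyl ether may be lost under the acidic ring closure, or the formamide acetal may O-methylate the phenol. The fallback sets out from 1 and inverts the order of ring closure and etherification, using the symmetry of 1. Condensation with N,N-dimethylformamide dimethyl acetal would give (E)-1-(2,6-dihydroxy-4-methoxyphenyl)-3-(dimethylamino)prop-2-en-1-one F9, not isolated; either hydroxyl closes to the same product on treatment with aqueous acid, 5-hydroxy-7-methoxychromen-4-one F10. Mitsunobu etherification of the chelated 5-OH (3-methylbut-2-en-1-ol, PPh3, diisopropyl azodicarboxylate, THF, 0 °C to rt) then installs the prenyl ether under neutral conditions, and the fallback comes back to the route at 5.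

**Further compounds**
F1 | step 6 | 5-acetoxy-7-methoxy-8-prenylchromen-4-one | COc1cc(OC(C)=O)c2c(=O)ccoc2c1CC=C(C)C
F2 | step 6 | (2S)-5-acetoxy-7-methoxy-2-[3,4-bis(methoxymethoxy)phenyl]-8-prenylchroman-4-one | COc1cc(OC(C)=O)c2c(c1CC=C(C)C)O[C@H](c1ccc(OCOC)c(OCOC)c1)CC2=O
F3 | step 3 | 2'-allyloxy-6'-hydroxy-4'-methoxyacetophenone | CC(=O)c1c(O)cc(OC)cc1OCC=C
F4 | step 3 | 2'-allyloxy-4'-methoxy-6'-(methoxymethoxy)acetophenone | CC(=O)c1c(OCOC)cc(OC)cc1OCC=C
F5 | step 3 | 3'-allyl-2'-hydroxy-4'-methoxy-6'-(methoxymethoxy)acetophenone | CC(=O)c1c(OCOC)cc(OC)c(CC=C)c1O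
F6 | step 3 | (E)-1-[3-allyl-2-hydroxy-4-methoxy-6-(methoxymethoxy)phenyl]-3-(dimethylamino)prop-2-en-1-one | CN(C)/C=C/C(=O)c1c(OCOC)cc(OC)c(CC=C)c1O
F7 | step 3 | 8-allyl-7-methoxy-5-(methoxymethoxy)chromen-4-one | COCOc1cc(OC)c(CC=C)c2occc(=O)c12
F8 | step 3 | 8-allyl-5-hydroxy-7-methoxychromen-4-one | COc1cc(O)c2c(=O)ccoc2c1CC=C
F9 | step 2 | (E)-1-(2,6-dihydroxy-4-methoxyphenyl)-3-(dimethylamino)prop-2-en-1-one | CN(C)/C=C/C(=O)c1c(O)cc(OC)cc1O
F10 | step 2 | 5-hydroxy-7-methoxychromen-4-one | COc1cc(O)c2c(=O)ccoc2c1
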